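Remark on the chemistry: ring atoms are numbered as in the target (C1 carries the carboxyl group, C2 is the vinylic CH, C3–C5 carry oxygen, C6 is the CH2), and this numbering is used for acyclic intermediates too; racemic solketal 4 is used because its stereocentre is destroyed in step 4; 6-methylheptanoic acid 14 and tigloyl chloride 17 are assumed purchasable; the C4 descriptor switches between R and S along the route only because the CIP ranking of C3 and C5 changes with their oxygen substituents, while the spatial arrangement stays the same.

## Analysis of the target

The target 19 is a cyclohex-1-ene-1-carboxylic acid: one carbocycle, a C1=C2 alkene conjugated to the free acid, a C6 methylene and three contiguous acyloxy stereocentres at C3 (R), C4 (R) and C5 (S). The three oxygens are all-trans (3,4-trans and 4,5-trans), so the ring is the mirror image of the 3-epi-shikimate skeleton, and natural shikimate and quinate have the wrong absolute configuration at C4 and C5. Each oxygen carries a different ester, 6-methylheptanoate at allylic C3, (E)-2-methylbut-2-enoate (tiglate) at C4 and acetate at C5, so three secondary hydroxyls of similar reactivity must be told apart. Sensitive points are base-induced acyl migration between vicinal oxygens once one of them is free, the conjugated tiglate and C1=C2 alkenes (which rule out hydrogenolysis), and the free acid, which must be released without base. Any intermediate with a C3 carbonyl and a C5 leaving group is one elimination away from an aromatic benzoate. The difficulty therefore lies in setting C4 and C5 in the unnatural series while keeping the three oxygens distinguishable. The strategy rests on this feature: with C3 as a ketone, C4–C5 is an aldol bond between the α-carbon of an α-alkoxy ketone (C4) and an aldehyde carbon (C5), and the C3 and C6 arms sit cis on the C1=C2 alkene. The open-chain keto-aldehyde is thus achiral and pre-folded, and ring closure leaves O4 as an ether, O5 as the only free hydroxyl and O3 as a carbonyl.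

## Retrosynthetic reasoning

Carboxyl group, 19 from 18. The acid is released last from tert-butyl ester 18 by alkyl–oxygen cleavage under acid. Base or hydrogenolysis is excluded because three carboxylic esters and two conjugated alkenes must survive. The forward step only has to ionise the tert-butyl group.

O4–acyl bond, 18 from 16 and 17. The tiglate is cut next and goes on last in the forward sense, because O4 has to be an ether while the ring is built and the enone is reduced. Alcohol 16 and acid chloride 17 result. The forward acylation must work on a hydroxyl flanked by two esters without setting them migrating.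

O4–benzyl bond, 16 from 15. O4 is carried as a 4-methoxybenzyl ether in 15. It is the one common ether that comes off oxidatively under buffered conditions, leaving esters and the electron-poor alkene alone.

O3–acyl bond, 15 from 13 and 14. In alcohol 13 the C3 hydroxyl is the only free one, so esterification with acid 14 needs no selectivity. Its only neighbour, O4, is an ether, so no migration path exists.

C3–H bond, 13 from 12. The C3 carbinol is taken back to enone 12. This removes one stereocentre from the problem and exposes the aldol retron. Forward, hydride must add 1,2 and from the axial direction so that the new hydroxyl is equatorial and trans to O4.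

O5–acetyl bond, 12 from 11. The acetate is placed on the only hydroxyl of ketol 11 before the ketone is reduced, so that O3 and O5 are never free together. The forward step must acylate a β-hydroxy ketone without eliminating it.

C4–C5 bond, 11 from 10 (key disconnection). Cutting the aldol bond opens the ring to keto-aldehyde 10, which has no stereocentre. No other ring bond of 11 gives an achiral precursor in which both reacting carbons are already held together by the alkene. Forward, a chiral secondary amine must form the C3=C4 enamine, close the six-membered ring onto the C5 aldehyde, choose the aldehyde face (C5) and the enamine geometry (C4), and stop before water is lost. Compound 10 is a vinylogous 1,3-dicarbonyl compound, so the amine will also rest reversibly on the aldehyde end; the catalyst and medium are chosen with that in mind.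

C5 aldehyde, 10 from 9. The aldehyde is kept as a dimethyl acetal in 9 until just before the ring closure, because free 10 is too enolisable to carry through an olefination.

C1=C2 bond, 9 from 3 and 8. The trisubstituted alkene is cut to phosphonate 3 and keto-aldehyde 8. This Horner–Wadsworth–Emmons union joins all six ring carbons in one step and gives the (E) isomer, the one with the two arms cis.

C1–C6 bond, 3 from 1 and 2. Phosphonate 3 is the C-alkylation product of phosphonoacetate 1 with bromoacetal 2.

Keto-aldehyde 8 from 7, 6, 4 and 5. The 1,2-dicarbonyl unit of 8 comes from double oxidation of diol 7. Diol 7 is obtained by etherifying acetonide 4 with benzylic chloride 5 to give 6 and then removing the acetonide. This is preferred to mono-etherification of a free ketose, which is hard to control.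

## Alternatives that were turned down

Alternative 1: cycloaddition followed by opening of an oxygen bridge. The disconnection cuts C1–C2 and C5–C6. Forward, furan A1 serves as the diene and 3-acryloyloxazolidin-2-one A2 as the dienophile in a Diels–Alder reaction catalysed by the divalent copper complex [Cu(tert-butyl-bis(oxazoline))](SbF6)2, which should give the endo oxabicycle A3. Base-induced β-elimination of the bridge oxygen from the C1 enolate then gives the C1=C2 alkene and the C5 hydroxyl.
- For: A1 and A2 are cheap, the asymmetric step is of a well-established catalytic type, and the carbocycle with C5 is made in one step. On step count and on precedent for the enantioselective event it is at least as strong as the chosen route, probably stronger.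
- Against: the cycloaddition of A1 is readily reversible. The dienol obtained on opening A3 is one dehydration from an aromatic ester. The key step sets only C5. C3 and C4 would have to come from an epoxidation of the C3=C4 alkene anti to O5 followed by opening at C3 with inversion. These are two substrate-controlled events whose face and site selectivity are uncertain for the all-trans pattern, and the oxazolidinone carried in from A2 must also be exchanged for the ester.
- Comparison: the chosen strategy sets two of the three centres in the ring-forming step and leaves the three oxygens in three different states by construction.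

Alternative 2: chiral-pool chain closed at C2–C3. The disconnection cuts the vinyl–carbinol bond. Forward, a chain built from diethyl L-tartrate A4 carries an (E)-enol triflate at C2 and an aldehyde at C3; reductive coupling of the two with CrCl2 and catalytic NiCl2 should close the ring to the all-trans acetonide A5.
- For: the natural tartrate enantiomer A4 already has the C4 and C5 configuration needed, so absolute configuration is certain. On that point it is stronger than an untested asymmetric closure.
- Against: C3 is created in the closure under weak control from a trans-fused dioxolane and may need correction. Both ends of A4 must be homologated, one into an enol triflate of defined geometry, which makes the chain long. Chromium is used in excess. O4 and O5 leave the key step inside one acetonide in A5, and once it is removed two similar trans hydroxyls must be told apart for tiglate and acetate.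
- Comparison: the chosen strategy reaches its ring precursor in six steps from achiral materials and never has O4 and O5 in the same state.

Alternative 3: pentose chain closed at C1–C6. The disconnection cuts C1–C6. Forward, conjugate addition of PMe3 at C2 turns an enoate into its C1 enolate, which alkylates intramolecularly at the bromide-bearing C6; elimination of the phosphine with mild base then regenerates the C1=C2 alkene and should give A7.
- For: all three stereocentres come from L-xylose A6, nothing is epimerisable, and the three oxygens already carry three different groups. A7 is the C3 silyl ether of compound 13, so its endgame is as short as the chosen one. On stereochemical certainty it is the strongest of the four.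
- Against: A6 is the unnatural, costly enantiomer of the pentose. Putting three different protecting groups on three contiguous secondary hydroxyls takes many steps. This phosphine-mediated alkylation is well documented for enones but much less for the weaker enoate acceptors. The C6 bromide sits next to the C5 acetate, which slows substitution and invites participation.
- Comparison: the chosen strategy is much shorter to the ring and uses cheap achiral materials, at the price of an asymmetric closure that must be proven.

Key step: step 7

## Route

Step 1
Reactants: 1 tert-butyl diethylphosphonoacetate; 2 bromoacetaldehyde dimethyl acetal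
Product: 3 tert-butyl 2-(diethoxyphosphoryl)-4,4-dimethoxybutanoate (racemic)
Conditions: NaH, DMF, 0 °C; then 2, NaI (cat.), 80 °C
Reagents that add atoms: none
Why: C-alkylation (SN2) of the stabilised sodium phosphonoacetate carbanion; the β,β-dialkoxy bromide is a slow electrophile, hence iodide catalysis and heat, and the more hindered product anion disfavours a second alkylation.

Step 2
Reactants: 4 racemic solketal, (2,2-dimethyl-1,3-dioxolan-4-yl)methanol; 5 4-methoxybenzyl chloride
Product: 6 4-[(4-methoxybenzyloxy)methyl]-2,2-dimethyl-1,3-dioxolane (racemic)
Conditions: NaH, Bu4NI (cat.), THF/DMF, 0 °C to rt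
Reagents that add atoms: none
Why: Williamson etherification of a primary alkoxide with a benzylic chloride, accelerated through the benzylic iodide.

Step 3
Reactants: 6 4-[(4-methoxybenzyloxy)methyl]-2,2-dimethyl-1,3-dioxolane
Product: 7 3-(4-methoxybenzyloxy)propane-1,2-diol (racemic)
Conditions: AcOH/H2O (4:1), 40 °C
Reagents that add atoms: none
Why: Acid-catalysed hydrolysis of the isopropylidene ketal; dilute acetic acid is too weak to ionise the 4-methoxybenzyl ether.

Step 4
Reactants: 7 3-(4-methoxybenzyloxy)propane-1,2-diol
Product: 8 3-(4-methoxybenzyloxy)-2-oxopropanal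
Conditions: (COCl)2, DMSO, CH2Cl2, −78 °C; Et3N, −78 to 0 °C; used crude
Reagents that add atoms: none
Why: Double Swern oxidation of a terminal 1,2-diol to the 1,2-keto-aldehyde; activated-DMSO oxidation does not cleave the C–C bond, and the racemic carbinol centre is erased. Crude 8 is used at once because such keto-aldehydes hydrate and oligomerise.

Step 5
Reactants: 3 tert-butyl 2-(diethoxyphosphoryl)-4,4-dimethoxybutanoate; 8 3-(4-methoxybenzyloxy)-2-oxopropanal
Product: 9 tert-butyl (E)-2-(2,2-dimethoxyethyl)-5-(4-methoxybenzyloxy)-4-oxopent-2-enoate
Conditions: LiCl, DBU, MeCN, 0 °C to rt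
Reagents that add atoms: none
Why: Horner–Wadsworth–Emmons olefination under Masamune–Roush conditions, which suit a base-sensitive aldehyde; the aldehyde carbonyl of 8 is far more electrophilic than its ketone. An α-substituted phosphonoacetate places the ester trans to the aldehyde-derived acyl group, and this (E) isomer is also the more stable one, so any (Z) isomer can be removed or equilibrated with a trace of iodine.

Step 6
Reactants: 9 tert-butyl (E)-2-(2,2-dimethoxyethyl)-5-(4-methoxybenzyloxy)-4-oxopent-2-enoate
Product: 10 tert-butyl (E)-5-(4-methoxybenzyloxy)-4-oxo-2-(2-oxoethyl)pent-2-enoate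
Conditions: 1 M aq. HCl/THF (1:3), 0 °C to rt, short time; used at once
Reagents that add atoms: water, O
Why: Hydrolysis of a dimethyl acetal under dilute aqueous acid, which the tert-butyl ester and the 4-methoxybenzyl ether tolerate; acid rather than base is used because 10 is a vinylogous 1,3-dicarbonyl compound that enolises readily.

Step 7
Reactants: 10 tert-butyl (E)-5-(4-methoxybenzyloxy)-4-oxo-2-(2-oxoethyl)pent-2-enoate
Product: 11 tert-butyl (4R,5S)-5-hydroxy-4-(4-methoxybenzyloxy)-3-oxocyclohex-1-ene-1-carboxylate
Conditions: D-proline (30 mol %), DMF/H2O (20:1), 0.02 M, 4 °C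
Reagents that add atoms: none
Why: D-Proline condenses reversibly with the C3 ketone and loss of the C4 proton gives the cross-conjugated 2-aminodiene (C3=C4 enamine); C4 then adds to the C5 aldehyde, which the (E)-alkene holds on the same side, and hydrolysis of the ring iminium releases 11 and the catalyst. The closest known reaction type is the proline-catalysed 6-enolendo aldol cyclisation of the Hajos–Parrish kind, and the same connectivity is closed when secondary amines carbocyclise 2-ene-1,5-dicarbonyl compounds. The single ring is closed in the 6-(enolendo)-exo-trig mode, forming C4–C5. C5 is set by the catalyst: in the anti-enamine the carboxylic acid hydrogen-bonds the aldehyde oxygen while the tether keeps C6 over C2, so only one aldehyde face reaches C4, and carrying the facial model of the Hajos–Parrish closure over to this tether predicts 5S for the (R)-amino acid. C4 is set by enamine geometry, the (E)-enamine with the 4-methoxybenzyloxy group anti to nitrogen leading to the 4,5-trans ketol, and since C4 is α to the ketone it can also settle to the trans-diequatorial isomer. Regiochemistry needs no control because only the C4 enamine can reach C5 through a six-membered transition state; condensation at the aldehyde end gives only a reversible push–pull aminodienone reservoir, which is why a secondary amine (a primary amine would close to a pyridinium salt) and a wet solvent are specified. The step must stop at the aldol stage, so low temperature, dilution and short contact are used to keep the ketol from losing water and aromatising.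

Step 8
Reactants: 11 tert-butyl (4R,5S)-5-hydroxy-4-(4-methoxybenzyloxy)-3-oxocyclohex-1-ene-1-carboxylate
Product: 12 tert-butyl (4R,5S)-5-acetoxy-4-(4-methoxybenzyloxy)-3-oxocyclohex-1-ene-1-carboxylate
Conditions: Ac2O, pyridine, DMAP (cat.), CH2Cl2, −20 to 0 °C
Reagents that add atoms: acetic anhydride, CC(=O)OC(C)=O
Why: DMAP-catalysed acylation of the only free hydroxyl; a weak base and low temperature are used because a β-acetoxy ketone can lose acetate by E1cB and aromatise, a loss that is slowed here because the equatorial C5–O bond is poorly aligned with the enol π system.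

Step 9
Reactants: 12 tert-butyl (4R,5S)-5-acetoxy-4-(4-methoxybenzyloxy)-3-oxocyclohex-1-ene-1-carboxylate
Product: 13 tert-butyl (3R,4S,5S)-5-acetoxy-3-hydroxy-4-(4-methoxybenzyloxy)cyclohex-1-ene-1-carboxylate
Conditions: NaBH4, CeCl3·7H2O, MeOH, −78 °C
Reagents that add atoms: none
Why: Luche reduction; CeCl3 enforces 1,2-addition to an enone whose β-carbon also carries an ester, and hydride should enter along the axial trajectory of the half-chair with O4 and O5 equatorial, giving the pseudo-equatorial C3 hydroxyl trans to O4. The low temperature also prevents base-induced loss of the C5 acetate.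

Step 10
Reactants: 13 tert-butyl (3R,4S,5S)-5-acetoxy-3-hydroxy-4-(4-methoxybenzyloxy)cyclohex-1-ene-1-carboxylate; 14 6-methylheptanoic acid
Product: 15 tert-butyl (3R,4R,5S)-5-acetoxy-4-(4-methoxybenzyloxy)-3-(6-methylheptanoyloxy)cyclohex-1-ene-1-carboxylate
Conditions: EDC·HCl, DMAP (cat.), CH2Cl2, 0 °C to rt
Reagents that add atoms: none
Why: Steglich esterification of the only free hydroxyl; its neighbour O4 is an ether and the C5 acetate is 1,3-related and diequatorial, so no acyl migration path is open.

Step 11
Reactants: 15 tert-butyl (3R,4R,5S)-5-acetoxy-4-(4-methoxybenzyloxy)-3-(6-methylheptanoyloxy)cyclohex-1-ene-1-carboxylate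
Product: 16 tert-butyl (3R,4R,5S)-5-acetoxy-4-hydroxy-3-(6-methylheptanoyloxy)cyclohex-1-ene-1-carboxylate
Conditions: DDQ, CH2Cl2/pH 7 phosphate buffer (10:1), 0 °C to rt
Reagents that add atoms: none
Why: Oxidative cleavage of the 4-methoxybenzyl ether by DDQ through the benzylic oxocarbenium ion and its hydrolysis; esters and the electron-poor alkene are inert, and the neutral buffer keeps the flanking esters from migrating.

Step 12
Reactants: 16 tert-butyl (3R,4R,5S)-5-acetoxy-4-hydroxy-3-(6-methylheptanoyloxy)cyclohex-1-ene-1-carboxylate; 17 tigloyl chloride, (E)-2-methylbut-2-enoyl chloride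
Product: 18 tert-butyl (3R,4R,5S)-5-acetoxy-3-(6-methylheptanoyloxy)-4-[(E)-2-methylbut-2-enoyloxy]cyclohex-1-ene-1-carboxylate
Conditions: pyridine, DMAP (cat.), CH2Cl2, 0 °C to rt
Reagents that add atoms: none
Why: Acylation of a hindered secondary hydroxyl through the acylpyridinium ion; the (E) geometry of the tiglate is the stable one, and the weak base and short contact limit migration of the neighbouring esters.

Step 13
Reactants: 18 tert-butyl (3R,4R,5S)-5-acetoxy-3-(6-methylheptanoyloxy)-4-[(E)-2-methylbut-2-enoyloxy]cyclohex-1-ene-1-carboxylate
Product: 19 (3R,4R,5S)-5-acetoxy-3-(6-methylheptanoyloxy)-4-[(E)-2-methylbut-2-enoyloxy]cyclohex-1-ene-1-carboxylic acid (target)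
Conditions: TFA/CH2Cl2 (1:4), 0 °C to rt
Reagents that add atoms: none
Why: Acidolysis of the tert-butyl ester with loss of isobutene; the three other esters are stable to acid, and the allylic C3–O bond should not ionise because the alkene is conjugated to the carboxyl group.

## Compound list

1 | tert-butyl diethylphosphonoacetate | CCOP(=O)(CC(=O)OC(C)(C)C)OCC | starting material
2 | bromoacetaldehyde dimethyl acetal | COC(CBr)OC | starting material
3 | tert-butyl 2-(diethoxyphosphoryl)-4,4-dimethoxybutanoate (racemic) | CCOP(=O)(OCC)C(CC(OC)OC)C(=O)OC(C)(C)C | intermediate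
4 | racemic solketal, (2,2-dimethyl-1,3-dioxolan-4-yl)methanol | CC1(C)OCC(CO)O1 | starting material
5 | 4-methoxybenzyl chloride | COc1ccc(CCl)cc1 | starting material
6 | 4-[(4-methoxybenzyloxy)methyl]-2,2-dimethyl-1,3-dioxolane (racemic) | COc1ccc(COCC2COC(C)(C)O2)cc1 | intermediate
7 | 3-(4-methoxybenzyloxy)propane-1,2-diol (racemic) | COc1ccc(COCC(O)CO)cc1 | intermediate
8 | 3-(4-methoxybenzyloxy)-2-oxopropanal | COc1ccc(COCC(=O)C=O)cc1 | intermediate
9 | tert-butyl (E)-2-(2,2-dimethoxyethyl)-5-(4-methoxybenzyloxy)-4-oxopent-2-enoate | COC(OC)C/C(C(=O)OC(C)(C)C)=C\C(=O)COCc1ccc(OC)cc1 | intermediate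
10 | tert-butyl (E)-5-(4-methoxybenzyloxy)-4-oxo-2-(2-oxoethyl)pent-2-enoate | O=CC/C(C(=O)OC(C)(C)C)=C\C(=O)COCc1ccc(OC)cc1 | intermediate
11 | tert-butyl (4R,5S)-5-hydroxy-4-(4-methoxybenzyloxy)-3-oxocyclohex-1-ene-1-carboxylate | COc1ccc(CO[C@@H]2[C@@H](O)CC(C(=O)OC(C)(C)C)=CC2=O)cc1 | intermediate
12 | tert-butyl (4R,5S)-5-acetoxy-4-(4-methoxybenzyloxy)-3-oxocyclohex-1-ene-1-carboxylate | COc1ccc(CO[C@@H]2[C@@H](OC(C)=O)CC(C(=O)OC(C)(C)C)=CC2=O)cc1 | intermediate
13 | tert-butyl (3R,4S,5S)-5-acetoxy-3-hydroxy-4-(4-methoxybenzyloxy)cyclohex-1-ene-1-carboxylate | COc1ccc(CO[C@@H]2[C@@H](OC(C)=O)CC(C(=O)OC(C)(C)C)=C[C@H]2O)cc1 | intermediate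
14 | 6-methylheptanoic acid | CC(C)CCCCC(=O)O | starting material
15 | tert-butyl (3R,4R,5S)-5-acetoxy-4-(4-methoxybenzyloxy)-3-(6-methylheptanoyloxy)cyclohex-1-ene-1-carboxylate | COc1ccc(CO[C@@H]2[C@@H](OC(C)=O)CC(C(=O)OC(C)(C)C)=C[C@H]2OC(=O)CCCCC(C)C)cc1 | intermediate
16 | tert-butyl (3R,4R,5S)-5-acetoxy-4-hydroxy-3-(6-methylheptanoyloxy)cyclohex-1-ene-1-carboxylate | O[C@@H]1[C@@H](OC(C)=O)CC(C(=O)OC(C)(C)C)=C[C@H]1OC(=O)CCCCC(C)C | intermediate
17 | tigloyl chloride, (E)-2-methylbut-2-enoyl chloride | C/C=C(\C)C(=O)Cl | starting material
18 | tert-butyl (3R,4R,5S)-5-acetoxy-3-(6-methylheptanoyloxy)-4-[(E)-2-methylbut-2-enoyloxy]cyclohex-1-ene-1-carboxylate | C/C=C(\C)C(=O)O[C@@H]1[C@@H](OC(C)=O)CC(C(=O)OC(C)(C)C)=C[C@H]1OC(=O)CCCCC(C)C | intermediate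
19 | (3R,4R,5S)-5-acetoxy-3-(6-methylheptanoyloxy)-4-[(E)-2-methylbut-2-enoyloxy]cyclohex-1-ene-1-carboxylic acid | C/C=C(\C)C(=O)O[C@@H]1[C@@H](OC(C)=O)CC(C(=O)O)=C[C@H]1OC(=O)CCCCC(C)C | target

## Step count and least certain steps

Total: 13 steps. Longest linear sequence: 12 steps (steps 2 to 13, from 4).

Step 7 (key step). What may go wrong: the amine is expected to rest largely on the aldehyde end of 10 as a push–pull aminodienone, so turnover through the C3 enamine is slow, closure through the free enol can compete without facial control, and the ketol may form with low enantiomeric purity; long contact also favours loss of water from C5 and aromatisation. If the facial sense proves opposite to the model, the other antipode of the catalyst is used. Fallback (resolution in place of asymmetric catalysis): it sets out from 10. Closure with an achiral secondary amine salt (pyrrolidine, AcOH, wet DMF, 4 °C) should give 11 together with its antipode, tert-butyl (4S,5R)-5-hydroxy-4-(4-methoxybenzyloxy)-3-oxocyclohex-1-ene-1-carboxylate F1. Lipase-catalysed transesterification (Burkholderia cepacia lipase, vinyl acetate, tert-butyl methyl ether) is expected, by the empirical rule for secondary alcohols with the larger branch at C4, to acetylate the (5R)-alcohol faster. This would give tert-butyl (4S,5R)-5-acetoxy-4-(4-methoxybenzyloxy)-3-oxocyclohex-1-ene-1-carboxylate F2 and leave 11, which is separated and rejoins the route at 11.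

Step 8. What may go wrong: base-induced E1cB loss of the new C5 acetate from the β-acetoxy ketone, followed by tautomerisation to the phenol; the driving force is aromatisation. Fallback (O5 carried as a silyl ether through the ketone stage): it sets out from 11. Silylation (Et3SiCl, imidazole, DMF, 0 °C) gives tert-butyl (4R,5S)-4-(4-methoxybenzyloxy)-3-oxo-5-(triethylsilyloxy)cyclohex-1-ene-1-carboxylate F3, whose leaving group is much poorer than acetate. Luche reduction as in step 9 then gives tert-butyl (3R,4S,5S)-3-hydroxy-4-(4-methoxybenzyloxy)-5-(triethylsilyloxy)cyclohex-1-ene-1-carboxylate F4, and Steglich esterification with 14 gives tert-butyl (3R,4S,5S)-4-(4-methoxybenzyloxy)-3-(6-methylheptanoyloxy)-5-(triethylsilyloxy)cyclohex-1-ene-1-carboxylate F5. HF·pyridine in THF removes the silyl group to give tert-butyl (3R,4R,5S)-5-hydroxy-4-(4-methoxybenzyloxy)-3-(6-methylheptanoyloxy)cyclohex-1-ene-1-carboxylate F6. Acetylation (Ac2O, pyridine, DMAP), now with no ketone present, gives 15, where the route is rejoined.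

Step 9. What may go wrong: poor facial selectivity of hydride delivery, because the equatorial C4 substituent next to the carbonyl can hinder the axial trajectory, so that part of the material is reduced to the pseudo-axial (3S) alcohol. Fallback (configuration corrected by inversion instead of by the reduction): it sets out from 12. The epimer formed in the reduction, tert-butyl (3S,4S,5S)-5-acetoxy-3-hydroxy-4-(4-methoxybenzyloxy)cyclohex-1-ene-1-carboxylate F7, is separated and esterified with 14 under Mitsunobu conditions (PPh3, DIAD, THF, 0 °C). Inversion at C3 gives 15 directly, so both epimers of the reduction converge on 15.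

Step 6. What may go wrong: enolisation and double-bond migration of the liberated β,γ-unsaturated aldehyde, or acid-promoted closure and self-condensation of the 2-ene-1,5-dicarbonyl system during aqueous hydrolysis. Fallback (aldehyde unveiled by neutral oxidation instead of hydrolysis): it sets out from 1 and 8. Alkylation of 1 with (2-bromoethoxy)(tert-butyl)dimethylsilane (NaH, DMF, 60 °C), a better electrophile than 2, gives tert-butyl 4-(tert-butyldimethylsilyloxy)-2-(diethoxyphosphoryl)butanoate F8. Olefination with 8 as in step 5 gives tert-butyl (E)-2-[2-(tert-butyldimethylsilyloxy)ethyl]-5-(4-methoxybenzyloxy)-4-oxopent-2-enoate F9. HF·pyridine in THF gives tert-butyl (E)-2-(2-hydroxyethyl)-5-(4-methoxybenzyloxy)-4-oxopent-2-enoate F10. Dess–Martin periodinane with NaHCO3 in CH2Cl2 gives 10, where the route is rejoined.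

## Further compounds

F1 | step 7 | tert-butyl (4S,5R)-5-hydroxy-4-(4-methoxybenzyloxy)-3-oxocyclohex-1-ene-1-carboxylate | COc1ccc(CO[C@H]2[C@H](O)CC(C(=O)OC(C)(C)C)=CC2=O)cc1
F2 | step 7 | tert-butyl (4S,5R)-5-acetoxy-4-(4-methoxybenzyloxy)-3-oxocyclohex-1-ene-1-carboxylate | COc1ccc(CO[C@H]2[C@H](OC(C)=O)CC(C(=O)OC(C)(C)C)=CC2=O)cc1
F3 | step 8 | tert-butyl (4R,5S)-4-(4-methoxybenzyloxy)-3-oxo-5-(triethylsilyloxy)cyclohex-1-ene-1-carboxylate | COc1ccc(CO[C@@H]2[C@@H](O[Si](CC)(CC)CC)CC(C(=O)OC(C)(C)C)=CC2=O)cc1
F4 | step 8 | tert-butyl (3R,4S,5S)-3-hydroxy-4-(4-methoxybenzyloxy)-5-(triethylsilyloxy)cyclohex-1-ene-1-carboxylate | COc1ccc(CO[C@@H]2[C@@H](O[Si](CC)(CC)CC)CC(C(=O)OC(C)(C)C)=C[C@H]2O)cc1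
F5 | step 8 | tert-butyl (3R,4S,5S)-4-(4-methoxybenzyloxy)-3-(6-methylheptanoyloxy)-5-(triethylsilyloxy)cyclohex-1-ene-1-carboxylate | COc1ccc(CO[C@@H]2[C@@H](O[Si](CC)(CC)CC)CC(C(=O)OC(C)(C)C)=C[C@H]2OC(=O)CCCCC(C)C)cc1
F6 | step 8 | tert-butyl (3R,4R,5S)-5-hydroxy-4-(4-methoxybenzyloxy)-3-(6-methylheptanoyloxy)cyclohex-1-ene-1-carboxylate | COc1ccc(CO[C@@H]2[C@@H](O)CC(C(=O)OC(C)(C)C)=C[C@H]2OC(=O)CCCCC(C)C)cc1
F7 | step 9 | tert-butyl (3S,4S,5S)-5-acetoxy-3-hydroxy-4-(4-methoxybenzyloxy)cyclohex-1-ene-1-carboxylate | COc1ccc(CO[C@@H]2[C@@H](OC(C)=O)CC(C(=O)OC(C)(C)C)=C[C@@H]2O)cc1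
F8 | step 6 | tert-butyl 4-(tert-butyldimethylsilyloxy)-2-(diethoxyphosphoryl)butanoate (racemic) | CCOP(=O)(OCC)C(CCO[Si](C)(C)C(C)(C)C)C(=O)OC(C)(C)C
F9 | step 6 | tert-butyl (E)-2-[2-(tert-butyldimethylsilyloxy)ethyl]-5-(4-methoxybenzyloxy)-4-oxopent-2-enoate | CC(C)(C)[Si](C)(C)OCC/C(C(=O)OC(C)(C)C)=C\C(=O)COCc1ccc(OC)cc1
F10 | step 6 | tert-butyl (E)-2-(2-hydroxyethyl)-5-(4-methoxybenzyloxy)-4-oxopent-2-enoate | OCC/C(C(=O)OC(C)(C)C)=C\C(=O)COCc1ccc(OC)cc1
A1 | alternative 1 | furan | c1ccoc1
A2 | alternative 1 | 3-acryloyloxazolidin-2-one | C=CC(=O)N1CCOC1=O
A3 | alternative 1 | endo 3-[(1S,2S,4S)-7-oxabicyclo[2.2.1]hept-5-ene-2-carbonyl]oxazolidin-2-one | O=C(N1CCOC1=O)[C@H]1C[C@H]2C=C[C@@H]1O2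
A4 | alternative 2 | diethyl L-tartrate, diethyl (2R,3R)-2,3-dihydroxybutanedioate | CCOC(=O)[C@H](O)[C@@H](O)C(=O)OCC
A5 | alternative 2 | tert-butyl (3R,4S,5S)-3-hydroxy-4,5-(isopropylidenedioxy)cyclohex-1-ene-1-carboxylate, all-trans | C1[C@@H]2OC(C)(C)O[C@H]2[C@H](O)C=C1C(=O)OC(C)(C)C
A6 | alternative 3 | L-xylose, (2S,3R,4S)-2,3,4,5-tetrahydroxypentanal | O=C[C@@H](O)[C@H](O)[C@@H](O)CO
A7 | alternative 3 | tert-butyl (3R,4R,5S)-5-acetoxy-3-(tert-butyldimethylsilyloxy)-4-(4-methoxybenzyloxy)cyclohex-1-ene-1-carboxylate, all-trans | C1[C@H](OC(C)=O)[C@@H](OCc2ccc(OC)cc2)[C@H](O[Si](C)(C)C(C)(C)C)C=C1C(=O)OC(C)(C)C
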